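**Retrosynthetic overview**
1. The cyclohexene ring is made first: (E)-cinnamaldehyde 1 + (E)-β-ocimene 2 give aldehyde 3 by an enantioselective iminium Diels–Alder reaction, which sets all three stereocentres.
2. The formyl carbon of 3 is turned into an acyl-anion equivalent, the N-tert-butylhydrazone 4.
3. Aryl partner: commercial benzofuranone 5 is reduced and dehydrated (alcohol 6) to 4,6-dimethoxybenzofuran 7, which aromatises the furan ring, and is then brominated at C7 to give 8.
4. Key disconnection, aryl C7–C(=O): palladium-catalysed C-arylation of 4 with 8, then hydrolysis (through 9 and 10) to ketone 11.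
5. Selective O-demethylation ortho to the ketone gives target 12.

Assumption: 2 is taken from the commercial E/Z ocimene mixture and used in excess; only the (E)-isomer reacts.

**Step 1**
Reactants: 1 (E)-cinnamaldehyde; 2 (E)-β-ocimene
Product: 3 (1R,2S,6R)-3-methyl-2-(3-methylbut-2-en-1-yl)-6-phenylcyclohex-3-ene-1-carbaldehyde
Conditions: (5R)-5-benzyl-2,2,3-trimethylimidazolidin-4-one hydrochloride (20 mol %), 2 (3 equiv), MeCN/H2O 95:5, rt, 48 h
Reagents that add atoms: none
Why: Iminium-ion organocatalytic Diels–Alder reaction, in which the diene adds to the face of the (E)-iminium not shielded by the benzyl group (C1 R, C6 R), the polarised dienophile bonds its β-carbon to the CH2 terminus of the diene, and the endo transition state places CHO cis to the prenyl group (C2 S).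

**Step 2**
Reactants: 3 (1R,2S,6R)-3-methyl-2-(3-methylbut-2-en-1-yl)-6-phenylcyclohex-3-ene-1-carbaldehyde
Product: 4 (E)-1-tert-butyl-2-{[(1R,2S,6R)-3-methyl-2-(3-methylbut-2-en-1-yl)-6-phenylcyclohex-3-en-1-yl]methylidene}hydrazine
Conditions: t-BuNHNH2·HCl (1.1 equiv), NaOAc (1.2 equiv), EtOH, rt, 2 h
Reagents that add atoms: tert-butylhydrazine hydrochloride, CC(C)(C)NN.Cl
Why: Buffered hydrazone condensation gives the N-tert-butylhydrazone, an acyl-anion equivalent whose azomethine carbon becomes nucleophilic on N–H deprotonation, without epimerising the α-stereocentre.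

**Step 3**
Reactants: 5 4,6-dimethoxy-1-benzofuran-3(2H)-one
Product: 7 4,6-dimethoxy-1-benzofuran, via 4,6-dimethoxy-2,3-dihydro-1-benzofuran-3-ol 6 (not isolated)
Conditions: NaBH4, MeOH/THF, 0 °C to rt; then 2 M HCl, rt
Reagents that add atoms: none
Why: Hydride reduction of the aryl ketone followed by acid-catalysed E1 dehydration of the benzylic alcohol, driven by aromatisation to the benzofuran.

**Step 4**
Reactants: 7 4,6-dimethoxy-1-benzofuran
Product: 8 7-bromo-4,6-dimethoxy-1-benzofuran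
Conditions: NBS (1.0 equiv), MeCN, −30 to 0 °C, dark
Reagents that add atoms: N-bromosuccinimide, O=C1CCC(=O)N1Br
Why: Electrophilic aromatic bromination at C7, which is para to the 4-methoxy group, ortho to the 6-methoxy group and the ring oxygen, and less hindered than C5, so it reacts before the furan double bond.

**Step 5**
Reactants: 4 (E)-1-tert-butyl-2-{[(1R,2S,6R)-3-methyl-2-(3-methylbut-2-en-1-yl)-6-phenylcyclohex-3-en-1-yl]methylidene}hydrazine; 8 7-bromo-4,6-dimethoxy-1-benzofuran
Product: 11 (4,6-dimethoxy-1-benzofuran-7-yl)[(1R,2S,6R)-3-methyl-2-(3-methylbut-2-en-1-yl)-6-phenylcyclohex-3-en-1-yl]methanone, via benzylic azo compound 9 (not isolated), via ketone N-tert-butylhydrazone 10 (not isolated)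
Conditions: Pd2(dba)3 (2.5 mol %), DPEphos (6 mol %), NaOtBu (1.5 equiv), toluene, 90 °C; then 2 M HCl/THF, rt
Reagents that add atoms: water, O
Why: Palladium-catalysed C-arylation of an N-tert-butylhydrazone (cross-coupling of an acyl-anion equivalent with an aryl bromide), in which the deprotonated hydrazone reductively eliminates through carbon because tert-butyl blocks nitrogen, the azo compound 9 tautomerises to 10 and is hydrolysed to the ketone, and C1 is never deprotonated so the three stereocentres are carried through.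

**Step 6**
Reactants: 11 (4,6-dimethoxy-1-benzofuran-7-yl)[(1R,2S,6R)-3-methyl-2-(3-methylbut-2-en-1-yl)-6-phenylcyclohex-3-en-1-yl]methanone
Product: 12 (6-hydroxy-4-methoxy-1-benzofuran-7-yl)[(1R,2S,6R)-3-methyl-2-(3-methylbut-2-en-1-yl)-6-phenylcyclohex-3-en-1-yl]methanone
Conditions: BCl3 (1 M in CH2Cl2, 2 equiv), CH2Cl2, −78 to −20 °C; then ice-water
Reagents that add atoms: none
Why: Chelation-controlled Lewis-acid ether cleavage, in which BCl3 bound to the ketone oxygen removes only the ortho (C6) methyl group and leaves the 4-methoxy group, the furan and, at low temperature, both trisubstituted alkenes intact.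

**Compound list**
1 | (E)-cinnamaldehyde | O=C/C=C/c1ccccc1 | starting material
2 | (E)-β-ocimene, (3E)-3,7-dimethylocta-1,3,6-triene | C=C/C(C)=C/CC=C(C)C | starting material
3 | (1R,2S,6R)-3-methyl-2-(3-methylbut-2-en-1-yl)-6-phenylcyclohex-3-ene-1-carbaldehyde | O=C[C@@H]1[C@H](CC=C(C)C)C(C)=CC[C@H]1c1ccccc1 | intermediate
4 | (E)-1-tert-butyl-2-{[(1R,2S,6R)-3-methyl-2-(3-methylbut-2-en-1-yl)-6-phenylcyclohex-3-en-1-yl]methylidene}hydrazine | CC(C)(C)N/N=C/[C@@H]1[C@H](CC=C(C)C)C(C)=CC[C@H]1c1ccccc1 | intermediate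
5 | 4,6-dimethoxy-1-benzofuran-3(2H)-one | COc1cc(OC)c2c(c1)OCC2=O | starting material
6 | 4,6-dimethoxy-2,3-dihydro-1-benzofuran-3-ol (racemic; not isolated) | COc1cc(OC)c2c(c1)OCC2O | intermediate
7 | 4,6-dimethoxy-1-benzofuran | COc1cc(OC)c2ccoc2c1 | intermediate
8 | 7-bromo-4,6-dimethoxy-1-benzofuran | COc1cc(OC)c(Br)c2occc12 | intermediate
9 | (E)-1-tert-butyl-2-{(4,6-dimethoxy-1-benzofuran-7-yl)[(1R,2S,6R)-3-methyl-2-(3-methylbut-2-en-1-yl)-6-phenylcyclohex-3-en-1-yl]methyl}diazene (epimers at the new CH; not isolated) | CC(C)(C)/N=N/C(c1c(OC)cc(OC)c2ccoc12)[C@@H]1[C@H](CC=C(C)C)C(C)=CC[C@H]1c1ccccc1 | intermediate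
10 | 1-tert-butyl-2-{(4,6-dimethoxy-1-benzofuran-7-yl)[(1R,2S,6R)-3-methyl-2-(3-methylbut-2-en-1-yl)-6-phenylcyclohex-3-en-1-yl]methylidene}hydrazine (not isolated) | CC(C)(C)NN=C(c1c(OC)cc(OC)c2ccoc12)[C@@H]1[C@H](CC=C(C)C)C(C)=CC[C@H]1c1ccccc1 | intermediate
11 | (4,6-dimethoxy-1-benzofuran-7-yl)[(1R,2S,6R)-3-methyl-2-(3-methylbut-2-en-1-yl)-6-phenylcyclohex-3-en-1-yl]methanone | COc1cc(OC)c(C(=O)[C@@H]2[C@H](CC=C(C)C)C(C)=CC[C@H]2c2ccccc2)c2occc12 | intermediate
12 | (6-hydroxy-4-methoxy-1-benzofuran-7-yl)[(1R,2S,6R)-3-methyl-2-(3-methylbut-2-en-1-yl)-6-phenylcyclohex-3-en-1-yl]methanone | COc1cc(O)c(C(=O)[C@@H]2[C@H](CC=C(C)C)C(C)=CC[C@H]2c2ccccc2)c2occc12 | target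

**Totals**
Total step count: 6. Longest linear sequence: 4 steps (1 → 2 → 5 → 6, or 3 → 4 → 5 → 6).

**Steps most likely to fail, and fallbacks**

Step 5 is the riskiest: the bromide has two ortho substituents and is electron-rich, and the hydrazone is α-branched, so oxidative addition and the C–C reductive elimination may both be slow. The fallback sets out from bromide 8 and aldehyde 3 and joins them with normal polarity. Bromine–lithium exchange on 8 (n-BuLi, THF, −78 °C) gives (4,6-dimethoxy-1-benzofuran-7-yl)lithium F1. Adding 3 gives (4,6-dimethoxy-1-benzofuran-7-yl)[(1R,2S,6R)-3-methyl-2-(3-methylbut-2-en-1-yl)-6-phenylcyclohex-3-en-1-yl]methanol F2 as a mixture of carbinol epimers. Oxidation with Dess–Martin periodinane (NaHCO3, CH2Cl2) comes back to the route at ketone 11.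

Step 1 is next: a β-aryl enal is a sluggish iminium dienophile towards an acyclic diene, and some of the regioisomeric and exo adducts may form. The fallback sets out from ocimene 2 and uses a chiral auxiliary. (4R)-4-Benzyl-3-[(2E)-3-phenylprop-2-enoyl]-1,3-oxazolidin-2-one F3 is made from commercial (E)-cinnamoyl chloride and lithiated (R)-4-benzyl-1,3-oxazolidin-2-one. Its Et2AlCl chelate (1.4 equiv, CH2Cl2, −20 °C) reacts with 2 on the face opposite the benzyl group, through the endo transition state, to give (4R)-4-benzyl-3-{[(1R,2S,6R)-3-methyl-2-(3-methylbut-2-en-1-yl)-6-phenylcyclohex-3-en-1-yl]carbonyl}-1,3-oxazolidin-2-one F4. LiBH4 (THF/MeOH, 0 °C) releases [(1R,2S,6R)-3-methyl-2-(3-methylbut-2-en-1-yl)-6-phenylcyclohex-3-en-1-yl]methanol F5, and Dess–Martin oxidation comes back to the route at aldehyde 3.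

Step 4 is third: bromination could also occur at C5, go twice, or attack the furan C2=C3 bond. The fallback sets out from benzofuranone 5 and changes the order, so that bromine is introduced while the furan double bond does not yet exist. NBS (MeCN, 0 °C) gives 7-bromo-4,6-dimethoxy-1-benzofuran-3(2H)-one F6. NaBH4 in MeOH, then 2 M HCl, takes it through 7-bromo-4,6-dimethoxy-2,3-dihydro-1-benzofuran-3-ol F7 and comes back to the route at bromide 8, bypassing 7.

**Further compounds**
F1 | step 5 | (4,6-dimethoxy-1-benzofuran-7-yl)lithium | [Li]c1c(OC)cc(OC)c2ccoc12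
F2 | step 5 | (4,6-dimethoxy-1-benzofuran-7-yl)[(1R,2S,6R)-3-methyl-2-(3-methylbut-2-en-1-yl)-6-phenylcyclohex-3-en-1-yl]methanol (carbinol epimers) | COc1cc(OC)c(C(O)[C@@H]2[C@H](CC=C(C)C)C(C)=CC[C@H]2c2ccccc2)c2occc12
F3 | step 1 | (4R)-4-benzyl-3-[(2E)-3-phenylprop-2-enoyl]-1,3-oxazolidin-2-one | O=C(/C=C/c1ccccc1)N1[C@H](Cc2ccccc2)COC1=O
F4 | step 1 | (4R)-4-benzyl-3-{[(1R,2S,6R)-3-methyl-2-(3-methylbut-2-en-1-yl)-6-phenylcyclohex-3-en-1-yl]carbonyl}-1,3-oxazolidin-2-one | O=C([C@@H]1[C@H](CC=C(C)C)C(C)=CC[C@H]1c1ccccc1)N1[C@H](Cc2ccccc2)COC1=O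
F5 | step 1 | [(1R,2S,6R)-3-methyl-2-(3-methylbut-2-en-1-yl)-6-phenylcyclohex-3-en-1-yl]methanol | OC[C@@H]1[C@H](CC=C(C)C)C(C)=CC[C@H]1c1ccccc1
F6 | step 4 | 7-bromo-4,6-dimethoxy-1-benzofuran-3(2H)-one | COc1cc(OC)c(Br)c2OCC(=O)c12
F7 | step 4 | 7-bromo-4,6-dimethoxy-2,3-dihydro-1-benzofuran-3-ol (racemic) | COc1cc(OC)c(Br)c2OCC(O)c12
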